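Numbering used throughout: ring O1, C2 (acrylic acid), C3, C4, C5 (side chain), C6; chain C7, C8, C9 (carbinol), C10 (methylidene-bearing carbon).
Cuts, in retrosynthetic order: the acrylic acid (back to a CH2CO2Et arm on C2), C9–C10 (aldehyde plus the alkenyl triflate of geranylacetone), C8–C9 (CO onto a vinyl group), then the ring bond C5–C6 together with O1–C6.
Enabling feature: C6 of the oxane is an unsubstituted OCH2 beside the branch carbon C5, so O1=C6 can be a formaldehyde-level oxocarbenium (from a MEM ether on O1) and C5 the γ-carbon of an allylsilane, whose C7=C8 is left as a vinyl group.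
Forward order: keto ester → C2 carbinol → MEM ether → allylsilane → the only ring (oxane) closes in step 4; the chain then grows from the vinyl group (CO, then the C10–C22 alkenyl unit) and the acrylic acid is made last.
Stereochemistry: C2 from a ketoreductase; C5 relayed from C2 in the chair transition state of the ring closure (trans-2,5); C9 from a CBS reduction of the enone.

Key step: step 4

Assumption: the cross-metathesis of step 3 is expected to give mainly the E allylsilane; any Z isomer carried along should close to the same oxane, because the alkene geometry is erased when the vinyl group forms.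

Step 1
Reactants: 1 ethyl 3-oxohept-6-enoate
Product: 2 ethyl (3R)-3-hydroxyhept-6-enoate
Conditions: (R)-selective ketoreductase, NADP+ (cat.), i-PrOH, aq. KH2PO4/K2HPO4 buffer pH 7, 30 °C
Reagents that add atoms: none
Why: Enzymatic ketone reduction with isopropanol-driven cofactor recycling; the enzyme pocket delivers hydride to one face of the β-keto ester, so an (R)-selective enzyme from a commercial panel should set the future C2 without touching alkene or ester.

Step 2
Reactants: 2 ethyl (3R)-3-hydroxyhept-6-enoate; 3 2-methoxyethoxymethyl chloride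
Product: 4 ethyl (3R)-3-[(2-methoxyethoxy)methoxy]hept-6-enoate
Conditions: MEMCl, i-Pr2NEt, CH2Cl2, 0 °C → rt
Reagents that add atoms: 2-methoxyethoxymethyl chloride (compound 3), COCCOCCl
Why: MEM ether formation (O-alkylation of a secondary alcohol by an α-chloro ether under a hindered amine base), which places the future C6 on O1 and is too weakly basic to dehydrate the β-hydroxy ester.

Step 3
Reactants: 4 ethyl (3R)-3-[(2-methoxyethoxy)methoxy]hept-6-enoate; 5 allyltrimethylsilane
Product: 6 ethyl (3R,6E)-3-[(2-methoxyethoxy)methoxy]-8-(trimethylsilyl)oct-6-enoate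
Conditions: allyltrimethylsilane (4 equiv), second-generation Grubbs catalyst RuCl2(=CHPh)(PCy3)(H2IMes) (5 mol %), CH2Cl2, 40 °C
Reagents that add atoms: allyltrimethylsilane (compound 5), C=CC[Si](C)(C)C
Why: Olefin cross-metathesis of two terminal alkenes with loss of ethylene; the excess of the readily dimerising silane should suppress homocoupling of 4 and the E allylsilane should predominate.

Step 4
Reactants: 6 ethyl (3R,6E)-3-[(2-methoxyethoxy)methoxy]-8-(trimethylsilyl)oct-6-enoate
Product: 8 ethyl 2-[(2R,5R)-5-ethenyloxan-2-yl]acetate, via methylene oxocarbenium ion 7 (not isolated)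
Conditions: SnCl4 (2 equiv), CH2Cl2, −78 → −20 °C; aq. NaHCO3
Reagents that add atoms: none
Why: SnCl4 binds the two oxygens of the methoxyethoxy unit and expels it, leaving the methylene oxocarbenium ion 7 (O1=C6); the γ-carbon of the allylsilane, C5, adds to C6, and the β-silyl cation gives up its silyl group to chloride so that C7=C8 emerges as a vinyl group. The closest known reaction type is the intramolecular Hosomi–Sakurai cyclisation of allylsilanes onto oxocarbenium ions released from MEM ethers, which gives 3-vinyl oxacycles. The oxane closes in a six-membered mode that is endo for the O1=C6 bond (both atoms in the ring) and exo for the alkene (C7 stays outside); bonding through C7 would need a seven-membered ring and a cation without β-silicon support. The new stereocentre C5 is controlled by C2 through a chair transition state in which the CH2CO2Et arm on C2 and the C5=C7 alkene both sit equatorial, which leads to the trans-2,5 ring (5R in 8). The step needs 1,4-diastereoselection and attack through the γ-carbon; the equatorial preference of both groups and the β-silicon effect should secure them, and the ester, a weaker donor than the chelating MEM unit, should remain a spectator at low temperature.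

Step 5
Reactants: 8 ethyl 2-[(2R,5R)-5-ethenyloxan-2-yl]acetate
Product: 9 ethyl 2-[(2R,5R)-5-(3-oxopropyl)oxan-2-yl]acetate
Conditions: Rh(acac)(CO)2 (1 mol %), Xantphos (4 mol %), CO/H2 (1:1, 10 bar), toluene, 80 °C
Reagents that add atoms: carbon monoxide, [C-]#[O+]
Why: Linear-selective rhodium-catalysed hydroformylation; the wide-bite-angle diphosphine and the branching at C5 should direct the formyl group (C9) to the terminal carbon, and no stereocentre is formed or touched.

Step 6
Reactants: 10 geranylacetone [(5E)-6,10-dimethylundeca-5,9-dien-2-one]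
Product: 12 (5E)-6,10-dimethylundeca-1,5,9-trien-2-yl trifluoromethanesulfonate, via potassium enolate 11 (not isolated)
Conditions: KN(SiMe3)2, THF, −78 °C; PhNTf2, −78 → 0 °C
Reagents that add atoms: N-phenylbis(trifluoromethanesulfonimide), O=S(=O)(N(c1ccccc1)S(=O)(=O)C(F)(F)F)C(F)(F)F
Why: Kinetic enolisation of a methyl ketone by a hindered amide base removes a methyl proton, and O-sulfonylation of enolate 11 (enol triflate formation) should give the 1,1-disubstituted alkenyl triflate with the E trisubstituted alkene untouched.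

Step 7
Reactants: 9 ethyl 2-[(2R,5R)-5-(3-oxopropyl)oxan-2-yl]acetate; 12 (5E)-6,10-dimethylundeca-1,5,9-trien-2-yl trifluoromethanesulfonate
Product: 14 ethyl 2-[(2R,5S)-5-[(7E)-3-hydroxy-8,12-dimethyl-4-methylidenetrideca-7,11-dien-1-yl]oxan-2-yl]acetate (both C9 epimers), via alkenylchromium dichloride 13 (not isolated)
Conditions: CrCl2 (4 equiv), NiCl2 (2 mol %), DMF, rt
Reagents that add atoms: none
Why: Nozaki–Hiyama–Kishi coupling, in which zerovalent nickel (formed by reduction with divalent chromium) inserts into the C–OTf bond and hands the alkenyl group to chromium to give the trivalent alkenylchromium 13, which adds to the aldehyde and not to the ester; C9 forms without control and is corrected in steps 8 and 9.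

Step 8
Reactants: 14 ethyl 2-[(2R,5S)-5-[(7E)-3-hydroxy-8,12-dimethyl-4-methylidenetrideca-7,11-dien-1-yl]oxan-2-yl]acetate (both C9 epimers)
Product: 15 ethyl 2-[(2R,5R)-5-[(7E)-8,12-dimethyl-4-methylidene-3-oxotrideca-7,11-dien-1-yl]oxan-2-yl]acetate
Conditions: Dess–Martin periodinane, CH2Cl2, 0 °C → rt
Reagents that add atoms: none
Why: Dess–Martin oxidation of a secondary allylic alcohol converges both C9 epimers on one enone under neutral conditions that leave the ester and the isolated alkenes alone; the enone is used at once.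

Step 9
Reactants: 15 ethyl 2-[(2R,5R)-5-[(7E)-8,12-dimethyl-4-methylidene-3-oxotrideca-7,11-dien-1-yl]oxan-2-yl]acetate
Product: 16 ethyl 2-[(2R,5S)-5-[(3R,7E)-3-hydroxy-8,12-dimethyl-4-methylidenetrideca-7,11-dien-1-yl]oxan-2-yl]acetate
Conditions: (S)-2-methyl-CBS-oxazaborolidine (20 mol %), catecholborane, toluene, −78 °C
Reagents that add atoms: none
Why: Corey–Bakshi–Shibata reduction, in which the ketone binds the catalyst boron anti to the α-branched alkenyl group (the larger substituent) and catecholborane delivers hydride to the exposed face, so the (S)-catalyst should give the 9R carbinol by 1,2-reduction only.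

Step 10
Reactants: 16 ethyl 2-[(2R,5S)-5-[(3R,7E)-3-hydroxy-8,12-dimethyl-4-methylidenetrideca-7,11-dien-1-yl]oxan-2-yl]acetate
Product: 17 2-[(2R,5S)-5-[(3R,7E)-3-hydroxy-8,12-dimethyl-4-methylidenetrideca-7,11-dien-1-yl]oxan-2-yl]acetaldehyde
Conditions: i-Bu2AlH (2.2 equiv), CH2Cl2, −78 °C; MeOH, aq. potassium sodium tartrate
Reagents that add atoms: none
Why: Partial reduction of an ester to the aldehyde by i-Bu2AlH at low temperature, with the first equivalent spent on the free hydroxyl; the cold conditions and the neighbouring ring oxygen should hold the reduction at the aldehyde level.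

Step 11
Reactants: 17 2-[(2R,5S)-5-[(3R,7E)-3-hydroxy-8,12-dimethyl-4-methylidenetrideca-7,11-dien-1-yl]oxan-2-yl]acetaldehyde
Product: 19 2-[(2R,5S)-5-[(3R,7E)-3-hydroxy-8,12-dimethyl-4-methylidenetrideca-7,11-dien-1-yl]oxan-2-yl]prop-2-enal, via Mannich base 18 (not isolated)
Conditions: CH2=NMe2+ I− (Eschenmoser's salt), Et3N, CH2Cl2, rt
Reagents that add atoms: N,N-dimethylmethyleneiminium iodide (Eschenmoser's salt), C=[N+](C)C.[I-]
Why: Mannich reaction of the aldehyde with the iminium salt gives β-amino aldehyde 18, which loses dimethylamine under the amine base (α-methylenation of an aldehyde); the free allylic alcohol does not interfere and the product has no α-hydrogen left.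

Step 12
Reactants: 19 2-[(2R,5S)-5-[(3R,7E)-3-hydroxy-8,12-dimethyl-4-methylidenetrideca-7,11-dien-1-yl]oxan-2-yl]prop-2-enal
Product: 20 2-[(2R,5S)-5-[(3R,7E)-3-hydroxy-8,12-dimethyl-4-methylidenetrideca-7,11-dien-1-yl]oxan-2-yl]prop-2-enoic acid (CNP0197923.2)
Conditions: NaClO2, NaH2PO4, 2-methylbut-2-ene, t-BuOH/H2O, 0 °C → rt
Reagents that add atoms: sodium chlorite, [Na+].[O-]Cl=O
Why: Pinnick oxidation of the α-substituted acrolein to the acrylic acid; the alkene scavenger traps hypochlorous acid, so the four C=C bonds and the allylic alcohol should be left untouched.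

Compound list
1 | ethyl 3-oxohept-6-enoate | C=CCCC(=O)CC(=O)OCC | starting material
2 | ethyl (3R)-3-hydroxyhept-6-enoate | C=CCC[C@H](CC(=O)OCC)O | intermediate
3 | 2-methoxyethoxymethyl chloride | COCCOCCl | starting material
4 | ethyl (3R)-3-[(2-methoxyethoxy)methoxy]hept-6-enoate | C=CCC[C@H](CC(=O)OCC)OCOCCOC | intermediate
5 | allyltrimethylsilane | C=CC[Si](C)(C)C | starting material
6 | ethyl (3R,6E)-3-[(2-methoxyethoxy)methoxy]-8-(trimethylsilyl)oct-6-enoate | C[Si](C)(C)C/C=C/CC[C@H](CC(=O)OCC)OCOCCOC | intermediate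
7 | methylene oxocarbenium ion of the C2 oxygen (O1=C6) | C[Si](C)(C)C/C=C/CC[C@H](CC(=O)OCC)[O+]=C | intermediate (not isolated)
8 | ethyl 2-[(2R,5R)-5-ethenyloxan-2-yl]acetate (trans) | C=C[C@H]1CC[C@H](CC(=O)OCC)OC1 | intermediate
9 | ethyl 2-[(2R,5R)-5-(3-oxopropyl)oxan-2-yl]acetate | O=CCC[C@H]1CC[C@H](CC(=O)OCC)OC1 | intermediate
10 | geranylacetone, (5E)-6,10-dimethylundeca-5,9-dien-2-one | CC(=O)CC/C=C(\C)CCC=C(C)C | starting material
11 | potassium (5E)-6,10-dimethylundeca-1,5,9-trien-2-olate | [K+].C=C([O-])CC/C=C(\C)CCC=C(C)C | intermediate (not isolated)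
12 | (5E)-6,10-dimethylundeca-1,5,9-trien-2-yl trifluoromethanesulfonate | C=C(OS(=O)(=O)C(F)(F)F)CC/C=C(\C)CCC=C(C)C | intermediate
13 | dichloro[(5E)-6,10-dimethylundeca-1,5,9-trien-2-yl]chromium | C=C([Cr](Cl)Cl)CC/C=C(\C)CCC=C(C)C | intermediate (not isolated)
14 | ethyl 2-[(2R,5S)-5-[(7E)-3-hydroxy-8,12-dimethyl-4-methylidenetrideca-7,11-dien-1-yl]oxan-2-yl]acetate, both C9 epimers | C=C(CC/C=C(\C)CCC=C(C)C)C(O)CC[C@H]1CC[C@H](CC(=O)OCC)OC1 | intermediate
15 | ethyl 2-[(2R,5R)-5-[(7E)-8,12-dimethyl-4-methylidene-3-oxotrideca-7,11-dien-1-yl]oxan-2-yl]acetate | C=C(CC/C=C(\C)CCC=C(C)C)C(=O)CC[C@H]1CC[C@H](CC(=O)OCC)OC1 | intermediate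
16 | ethyl 2-[(2R,5S)-5-[(3R,7E)-3-hydroxy-8,12-dimethyl-4-methylidenetrideca-7,11-dien-1-yl]oxan-2-yl]acetate | C=C(CC/C=C(\C)CCC=C(C)C)[C@H](O)CC[C@H]1CC[C@H](CC(=O)OCC)OC1 | intermediate
17 | 2-[(2R,5S)-5-[(3R,7E)-3-hydroxy-8,12-dimethyl-4-methylidenetrideca-7,11-dien-1-yl]oxan-2-yl]acetaldehyde | C=C(CC/C=C(\C)CCC=C(C)C)[C@H](O)CC[C@H]1CC[C@H](CC=O)OC1 | intermediate
18 | 3-(dimethylamino)-2-[(2R,5S)-5-[(3R,7E)-3-hydroxy-8,12-dimethyl-4-methylidenetrideca-7,11-dien-1-yl]oxan-2-yl]propanal (Mannich base, α-carbon unassigned) | C=C(CC/C=C(\C)CCC=C(C)C)[C@H](O)CC[C@H]1CC[C@H](C(CN(C)C)C=O)OC1 | intermediate (not isolated)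
19 | 2-[(2R,5S)-5-[(3R,7E)-3-hydroxy-8,12-dimethyl-4-methylidenetrideca-7,11-dien-1-yl]oxan-2-yl]prop-2-enal | C=C(CC/C=C(\C)CCC=C(C)C)[C@H](O)CC[C@H]1CC[C@H](C(=C)C=O)OC1 | intermediate
20 | 2-[(2R,5S)-5-[(3R,7E)-3-hydroxy-8,12-dimethyl-4-methylidenetrideca-7,11-dien-1-yl]oxan-2-yl]prop-2-enoic acid | C=C(CC/C=C(\C)CCC=C(C)C)[C@H](O)CC[C@H]1CC[C@H](C(=C)C(=O)O)OC1 | target

Total step count: 12.
Longest linear sequence: 11 steps (steps 1–5 and 7–12 from ethyl 3-oxohept-6-enoate); step 6 is a one-step side branch from geranylacetone.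

Steps most likely to fail

Step 4 (key step). The ionised MEM ether may simply lose the alkoxymethyl group, or the allylsilane may be protodesilylated, before the ring closes. The 1,4-relay from C2 to C5 may also be weak, because an axial group at C5 of an oxane is only mildly penalised. The fallback sets out from 2 and comes back at 9; it sets C5 with an auxiliary and closes the ring by a stereochemically inert SN2 reaction at C6, which is then the terminal alkene carbon of 2.
- Silylation of 2 (TBSCl, imidazole, DMF) would give ethyl (3R)-3-[(tert-butyldimethylsilyl)oxy]hept-6-enoate F1.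
- Hydroboration and oxidation (9-BBN, THF; NaBO3) would give ethyl (3R)-3-[(tert-butyldimethylsilyl)oxy]-7-hydroxyheptanoate F2.
- Oxidation with TEMPO/PhI(OAc)2 in aqueous MeCN would give (5R)-5-[(tert-butyldimethylsilyl)oxy]-7-ethoxy-7-oxoheptanoic acid F3.
- The mixed pivalic anhydride (t-BuCOCl, Et3N) would acylate (4S)-4-benzyl-1,3-oxazolidin-2-one in the presence of LiCl to give ethyl (3R)-7-[(4S)-4-benzyl-2-oxo-1,3-oxazolidin-3-yl]-3-[(tert-butyldimethylsilyl)oxy]-7-oxoheptanoate F4.
- Evans alkylation (NaN(SiMe3)2, THF, −78 °C; allyl bromide) would set C5 from the auxiliary alone and bring in C7–C9, giving ethyl (3R,6R)-6-{[(4S)-4-benzyl-2-oxo-1,3-oxazolidin-3-yl]carbonyl}-3-[(tert-butyldimethylsilyl)oxy]non-8-enoate F5.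
- NaBH4 in THF/H2O would cleave the imide reductively beside the ethyl ester to give ethyl (3R,6R)-3-[(tert-butyldimethylsilyl)oxy]-6-(hydroxymethyl)non-8-enoate F6.
- TsCl, Et3N and DMAP would give ethyl (3R,6R)-3-[(tert-butyldimethylsilyl)oxy]-6-{[(4-methylbenzenesulfonyl)oxy]methyl}non-8-enoate F7.
- Bu4NF in THF would remove the silyl group and let the freed C2 oxygen displace the tosylate, closing the ring to ethyl 2-[(2R,5R)-5-(prop-2-en-1-yl)oxan-2-yl]acetate F8.
- 9-BBN then NaBO3 would give ethyl 2-[(2R,5S)-5-(3-hydroxypropyl)oxan-2-yl]acetate F9, and Dess–Martin oxidation would return aldehyde 9.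

Step 6. Enolisation may also occur on the methylene side of the ketone, giving an internal enol triflate that cannot be removed and is carried into the coupling. The fallback sets out from 10 and comes back at 14, replacing steps 6 and 7.
- Condensation of 10 with 2,4,6-triisopropylbenzenesulfonohydrazide (MeOH, cat. HCl) would give geranylacetone 2,4,6-triisopropylbenzenesulfonylhydrazone F10.
- A Shapiro reaction (n-BuLi, 2 equiv, THF, −78 → 0 °C) removes the N–H and then a proton of the methyl group that lies syn to the sulfonamide. Loss of sulfinate and N2 should give [(5E)-6,10-dimethylundeca-1,5,9-trien-2-yl]lithium F11 as one regioisomer.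
- Recooled to −78 °C, F11 would be added to aldehyde 9, where the aldehyde should react ahead of the ester, to give 14.

Step 9. Facial discrimination at the ketone may be incomplete, because both flanking groups are long chains. The 9S epimer left behind could not be separated, since C9 is remote from the ring stereocentres. The fallback sets out from 14 and comes back at 16, replacing steps 8 and 9.
- A Sharpless kinetic resolution of the epimer mixture 14 (Ti(OiPr)4, L-(+)-diisopropyl tartrate, t-BuOOH 0.6 equiv, 4 Å sieves, CH2Cl2, −20 °C) should epoxidise only the 9S epimer.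
- This would give ethyl 2-[(2R,5S)-5-[(3S)-3-hydroxy-3-{(2R)-2-[(3E)-4,8-dimethylnona-3,7-dien-1-yl]oxiran-2-yl}propyl]oxan-2-yl]acetate F12.
- The 9R epimer 16 would remain and be separated from the more polar epoxy alcohol; the isolated trisubstituted alkenes are not allylic alcohols and should not react.

Further compounds
F1 | step 4 | ethyl (3R)-3-[(tert-butyldimethylsilyl)oxy]hept-6-enoate | C=CCC[C@H](CC(=O)OCC)O[Si](C)(C)C(C)(C)C
F2 | step 4 | ethyl (3R)-3-[(tert-butyldimethylsilyl)oxy]-7-hydroxyheptanoate | OCCCC[C@H](CC(=O)OCC)O[Si](C)(C)C(C)(C)C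
F3 | step 4 | (5R)-5-[(tert-butyldimethylsilyl)oxy]-7-ethoxy-7-oxoheptanoic acid | OC(=O)CCC[C@H](CC(=O)OCC)O[Si](C)(C)C(C)(C)C
F4 | step 4 | ethyl (3R)-7-[(4S)-4-benzyl-2-oxo-1,3-oxazolidin-3-yl]-3-[(tert-butyldimethylsilyl)oxy]-7-oxoheptanoate | O=C(CCC[C@H](CC(=O)OCC)O[Si](C)(C)C(C)(C)C)N1[C@@H](Cc2ccccc2)COC1=O
F5 | step 4 | ethyl (3R,6R)-6-{[(4S)-4-benzyl-2-oxo-1,3-oxazolidin-3-yl]carbonyl}-3-[(tert-butyldimethylsilyl)oxy]non-8-enoate | C=CC[C@H](C(=O)N1[C@@H](Cc2ccccc2)COC1=O)CC[C@H](CC(=O)OCC)O[Si](C)(C)C(C)(C)C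
F6 | step 4 | ethyl (3R,6R)-3-[(tert-butyldimethylsilyl)oxy]-6-(hydroxymethyl)non-8-enoate | C=CC[C@H](CO)CC[C@H](CC(=O)OCC)O[Si](C)(C)C(C)(C)C
F7 | step 4 | ethyl (3R,6R)-3-[(tert-butyldimethylsilyl)oxy]-6-{[(4-methylbenzenesulfonyl)oxy]methyl}non-8-enoate | C=CC[C@H](COS(=O)(=O)c1ccc(C)cc1)CC[C@H](CC(=O)OCC)O[Si](C)(C)C(C)(C)C
F8 | step 4 | ethyl 2-[(2R,5R)-5-(prop-2-en-1-yl)oxan-2-yl]acetate | C=CC[C@H]1CC[C@H](CC(=O)OCC)OC1
F9 | step 4 | ethyl 2-[(2R,5S)-5-(3-hydroxypropyl)oxan-2-yl]acetate | OCCC[C@H]1CC[C@H](CC(=O)OCC)OC1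
F10 | step 6 | geranylacetone 2,4,6-triisopropylbenzenesulfonylhydrazone | CC(=NNS(=O)(=O)c1c(C(C)C)cc(C(C)C)cc1C(C)C)CC/C=C(\C)CCC=C(C)C
F11 | step 6 | [(5E)-6,10-dimethylundeca-1,5,9-trien-2-yl]lithium | [Li]C(=C)CC/C=C(\C)CCC=C(C)C
F12 | step 9 | ethyl 2-[(2R,5S)-5-[(3S)-3-hydroxy-3-{(2R)-2-[(3E)-4,8-dimethylnona-3,7-dien-1-yl]oxiran-2-yl}propyl]oxan-2-yl]acetate | O[C@@H](CC[C@H]1CC[C@H](CC(=O)OCC)OC1)[C@@]1(CC/C=C(\C)CCC=C(C)C)CO1
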